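## Structural features

The target joins a fully substituted phloroglucinol dialdehyde (ring C1′–C6′) through the benzylic carbon C9′ to C1 of a trans-fused decalin (ring A: C1–C5 and C10; ring B: C5–C10); C9′ also carries an isobutyl group. The decalin is numbered so that C1 bears C9′, C4 the methyl carbinol, C5 and C10 are the ring-fusion carbons, and C7 bears the 2-hydroxypropan-2-yl group (C11); β denotes the face of the C10 methyl group. Five stereocentres form a contiguous chain, C9′ (S)–C1 (R)–C10 (R, quaternary)–C5 (S)–C4 (R), and C7 (S) stands alone in ring B. Relative to the C10 methyl, C9′ on C1 is β and equatorial, the C4 hydroxyl is β and axial (syn-diaxial to the C10 methyl), H5 is α, and the C7 substituent is β and equatorial. The fragile groups are the two tertiary alcohols (ionisation and elimination under Brønsted or Lewis acid), the two aldehydes (nucleophiles, hydrides) and the electron-rich arene (electrophiles, oxidants). The real difficulty lies in the quaternary C10 flanked by two further stereocentres, the axial C4 carbinol, and above all the acyclic C9′ centre, which no ring holds in place. Ring A with its C4 methyl and the 1,4-related carbon C9′ on C1 is a p-menthane; the key step exploits this by annulating ring B onto a carvone-derived ring A, forming C9–C10 and C5–C6 and fixing C10 from the existing C1 centre.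

## Logic of the disconnections

37 ⇒ 36. The three phenolic O–H groups are traced back to O–CH3 bonds. The free trihydroxy dialdehyde is acidic, chelating and easily oxidised, so it is released last. The forward step must cleave three aryl methyl ethers without ionising two tertiary alcohols, which calls for a basic, nucleophilic demethylation.

36 ⇒ 33 ⇒ 32. The two aryl–CHO bonds are cut, by way of the two aryl–Br bonds. Aldehydes would not survive the organometallic steps, so they follow the last C–C bond formation in the terpene part. The forward formylation must avoid Lewis acids, hence bromination followed by bromine–lithium exchange and a formamide quench.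

32 ⇒ 30. Both C11–CH3 bonds are cut, leaving an ester on C7. This reduces the hydroxyisopropyl group to a one-carbon unit and demands only that the ester be equatorial.

30 ⇒ 29 ⇒ 28 ⇒ 26. The C7–C11 bond is cut (carbonylation of an enol triflate), together with the C–H bonds added by hydrogenation. A C7 ketone is exactly what the annulation leaves in ring B. The forward hydrogenation must add to the α face at C7, and it also saturates the side chain.

26 ⇒ 25 ⇒ 22 + 23. The bond between the side-chain CH2 and the isopropenyl carbon and the C9′–H bond are cut, and the C7 carbonyl is masked as its dioxolane. The isobutyl-bearing stereocentre becomes a 1,1-disubstituted aryl alkene. The forward hydroboration must choose one alkene face under control of C1 and C10.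

22 ⇒ 18 + 19. The C9′–C1′ bond is cut at an sp2 carbon. This avoids adding a hindered aryl nucleophile to a hindered, enolisable ketone and avoids a benzylic cation next to C1. The demand is a cross-coupling between a di-ortho-substituted arylmetal and an α-branched alkenyl triflate.

18 ⇒ 17 ⇒ 16. The C5–H bond (through C5–Br) and the C4–O bond are cut, giving a tetrasubstituted C4=C5 alkene. Two adjacent stereocentres are removed at once. The forward steps need a bromonium ion on the α face, diaxial opening by water at C4, and hydrogen delivery to C5 on the α face.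

16 ⇒ 14 ⇒ 12. The alkenyl triflate goes back to a methyl ketone and this to the isopropenyl group by C=C cleavage, so the isopropenyl carbon of the chiral-pool material becomes C9′. The forward dihydroxylation must prefer the 1,1-disubstituted alkene over the hindered ring alkene.

12 ⇒ 11 ⇒ 9. The ketal goes back to the ketone, and the C3–H and C6–H bonds are cut to reveal a linear dienone. The forward reduction must be a 1,6-addition that leaves C4=C5.

9 ⇒ 4 + 5. The C9–C10 bond and the C5=C6 bond are cut, which removes ring B and leaves a monocyclic enone and a four-carbon enone. The forward step must enolise 4 at the α′ carbon only and alkylate anti to the isopropenyl group.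

4 ⇒ 1 + 2. The methyl group on the future C10 is cut, leading to the chiral-pool enone. The forward step is a kinetic α′-methylation.

## Other disconnections considered

Alternative 1: The cut is through the arene itself, at C1′–C6′ and C2′–C3′. In the forward step the ynol silyl ether A3, which carries the whole protected terpene on its propargylic carbon C9′, would add across C6 and C3 of the pyrone diester A2; the bridged lactone then loses CO2 to give the hexasubstituted arene A1.
- In its favour: all six ring substituents are placed in one neutral thermal step. The regiochemistry follows from the polarity of the partners (nucleophilic alkyne carbon C1′ to the electrophilic pyrone C6). Both carbonyl carbons arrive with the ring, so no formylation of an advanced intermediate is needed. On this point the alternative is better than the chosen plan, whose steps 15 and 16 are among its weaker ones. The silylated tertiary alcohols are at least as safe as the free alcohols of the chosen endgame.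
- Against it here: A3 already contains every stereocentre, so the step solves none of the stereochemical problems, and C9′ would have to be set as a propargylic centre by other means. An internal alkyne next to a branched carbon is a hindered dienophile and is expected to need forcing conditions. Afterwards two esters must be taken to the aldehyde level and three kinds of protecting group removed.
- Comparison: structurally the plans are complementary (arene against ring B). Mechanistically the pericyclic step is more predictable in regiochemistry but less certain in rate. In step economy it is expected to be longer, because the alkyne, the pyrone and the redox adjustment are added to a terpene synthesis of similar length.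

Alternative 2: The cuts are C4–C5 and C9–C10, both rings at once. Fe(acac)3 and PhSiH3 would transfer a hydrogen atom to the silyl enol ether of the acyclic trienone A5; the C4 α-silyloxy radical closes 6-endo on C5, and the C10 radical closes 6-endo on the vinyl ketone to give A4.
- In its favour: two rings, the quaternary C10, the trans fusion and the C4–O bond would come in one step. The C4 oxygen arrives with the skeleton, which is better than steps 7 and 8 of the chosen plan. The C7 ketone is the same handle as in the chosen plan (equal).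
- Against it here: A4 has the C1 ester axial and must be epimerised at C1. C9′ is only at the carboxyl level, so aryl, isobutyl and the C9′ configuration must all be built from an ester. The absolute configuration needs a separately made stereocentre in A5, whereas the chosen plan takes it from the chiral pool. A nucleophilic α-oxy radical adding to an unactivated trisubstituted alkene is polarity-mismatched, so premature reduction or 5-exo closure is a real risk.
- Comparison: ring construction is shorter, but assembling A5 and the side chain takes more steps, so overall step economy is about equal at best. Mechanistic risk is higher, and absolute stereocontrol is weaker.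

Alternative 3: The cut is C4–C5, acyl carbon to enone β-carbon. A carbene from a chiral triazolium salt would convert the aldehyde of A7 into an acyl anion equivalent that adds to one β-carbon of the cyclohexadienone, closing ring A and fixing C10 (product A6).
- In its favour: a C4 ketone is the ideal precursor of the axial carbinol by equatorial addition of a methyl-metal reagent, which is better than the chosen bromohydrin sequence. The aryl and isobutyl groups are in place before ring formation, so no coupling on a hindered late intermediate is needed (also better). The ring-B enone is a handle for C7 equal to the chosen ketone.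
- Against it here: the acyl carbon can only reach the β-carbon on the face from which the tether leaves C10, so the closure is expected to give the cis-fused isomer A8 first. A6 would then arise only by epimerisation at C5, which is not strongly biased toward trans in an angularly methylated 1-decalone. Because A7 already carries C1 and C9′, the two enone arms are diastereotopic and the catalyst must match or override the substrate. The vicinal acyclic centres C1 and C9′ must be built on a quaternary dienone, so the hardest problem is moved and not solved.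
- Comparison: the alternative sets C10 by catalyst, the chosen plan by a chiral-pool centre. Both ring closures are six-membered and favourable, but the ring fusion is uncertain in the alternative and deferred to a separate, controllable step in the chosen plan. Step economy is comparable and depends on the route to A7.

Key step: step 2

Remarks on the chemistry:
- Dissolving-metal reduction of the linear dienone 9 is taken to be a 1,6-addition (hydrogen at C3 and C6). The alkene that remains is therefore C4=C5 and not C3=C4, so the bromohydrin–debromination sequence is planned on C4=C5 and sets C4 and C5 together.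
- 4 is expected as a mixture at the methyl-bearing carbon (mainly 6R); both epimers give the same enolate 6.
- The structures of 1, 4 and 9 were compared with 37 centre by centre and agree; (S)-carvone is the correct enantiomer, and the descriptor at C1 changes from S (in 1 and 4) to R (in 9 and 37) only through a change in CIP priorities.
- The arene is introduced at an sp2 carbon and the formyl groups after the last Grignard step, because a benzylic cation at C9′, Lewis-acidic formylation and strong acid would endanger C1 or the tertiary alcohols.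

## Route

Step 1
Reactants: 1 (S)-(+)-carvone; 2 iodomethane
Product: 4 (5S,6R)-2,6-dimethyl-5-(prop-1-en-2-yl)cyclohex-2-en-1-one, via lithium α′-enolate of carvone 3 (not isolated)
Conditions: LiN(iPr)2, THF, −78 °C; MeI, −78 → 0 °C
Reagents that add atoms: iodomethane (2), CI
Why: Kinetic deprotonation at the only α′ position and SN2 methylation of the cross-conjugated enolate (enolate alkylation), mainly trans to the isopropenyl group; the new centre is lost again on enolisation in step 2.

Step 2
Reactants: 4 (5S,6R)-2,6-dimethyl-5-(prop-1-en-2-yl)cyclohex-2-en-1-one; 5 but-3-en-2-one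
Product: 9 (4aR,5R)-4a,8-dimethyl-5-(prop-1-en-2-yl)-4,4a,5,6-tetrahydronaphthalen-2(3H)-one, via lithium α′-enolate of the enone 6 (not isolated), via Michael adduct diketone 7 (not isolated), via aldol ketol 8 (not isolated)
Conditions: LiN(iPr)2 (1.05 equiv), THF, −78 °C; 5, −78 → −20 °C; then KOH, MeOH, 60 °C
Reagents that add atoms: but-3-en-2-one (5), CC(=O)C=C
Why: This is a Robinson annulation run through a preformed kinetic enolate: LiN(iPr)2 removes the only α′ hydrogen of 4 to give the cross-conjugated enolate 6, which adds in a Michael sense to but-3-en-2-one through the future C10 and forms C9–C10 (diketone 7). Under KOH in MeOH the methyl ketone enolises at its methyl group (the future C6) and attacks the ring carbonyl (C5), a 6-(enolexo)-exo-trig aldol closure that gives ketol 8; E1cB loss of water, helped by conjugation with C3=C4, gives the linear dienone 9. The only new stereocentre that survives is C10: in the half-chair enolate the isopropenyl group on the neighbouring carbon is held pseudoaxial by allylic strain with the enolate methyl, so the enone approaches the opposite face and the methyl ends up cis to the C1 substituent. The step needs α′ and not γ enolisation, which the kinetic amide base at low temperature and the single α′ hydrogen secure; it needs conjugate and not 1,2-addition, which the hindered tetrasubstituted enolate favours; and it needs facial selectivity, which the adjacent C1 centre supplies. The closest known reaction type is the alkylation and annulation of kinetic α′-enolates of 6-alkylcarvones anti to the isopropenyl group.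

Step 3
Reactants: 9 (4aR,5R)-4a,8-dimethyl-5-(prop-1-en-2-yl)-4,4a,5,6-tetrahydronaphthalen-2(3H)-one
Product: 11 (4aR,5R)-4a,8-dimethyl-5-(prop-1-en-2-yl)-3,4,4a,5,6,7-hexahydronaphthalen-2(1H)-one, via lithium dienolate 10 (not isolated)
Conditions: Li (2.2 equiv), NH3(l)–THF, −78 °C; isoprene; solid NH4Cl
Reagents that add atoms: none
Why: Dissolving-metal reduction of a linear dienone is a 1,6-addition: the dienyl anion is protonated at its terminus C3, dienolate 10 is not reduced further, and kinetic protonation at C6 on quenching should give the β,γ-enone with the tetrasubstituted C4=C5 bond. The isolated isopropenyl group is inert and no stereocentre is touched.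

Step 4
Reactants: 11 (4aR,5R)-4a,8-dimethyl-5-(prop-1-en-2-yl)-3,4,4a,5,6,7-hexahydronaphthalen-2(1H)-one
Product: 12 7,7-ethylenedioxy-1β-isopropenyl-4,10β-dimethyl-Δ4(5)-octalin (spiro-1,3-dioxolane of 11)
Conditions: HOCH2CH2OH, pyridinium p-toluenesulfonate (cat.), benzene, reflux, Dean–Stark
Reagents that add atoms: ethane-1,2-diol, OCCO
Why: Acid-catalysed ketalisation; the alkene stays in the β,γ-position (any conjugated isomer of 11 converges on the same ketal, as 4-en-3-ones give 5-ene ketals), and the ketal masks C7 through steps 5–10.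

Step 5
Reactants: 12 7,7-ethylenedioxy-1β-isopropenyl-4,10β-dimethyl-Δ4(5)-octalin
Product: 14 1β-acetyl-7,7-ethylenedioxy-4,10β-dimethyl-Δ4(5)-octalin, via vicinal diol 13 (not isolated)
Conditions: OsO4 (2 mol %), NaIO4, 2,6-lutidine, dioxane–H2O (3:1), 23 °C
Reagents that add atoms: osmium tetroxide, O=[Os](=O)(=O)=O (oxygen donor, re-formed by sodium periodate, [Na+].[O-]I(=O)(=O)=O); water, O
Why: Lemieux–Johnson cleavage: OsO4 should dihydroxylate the unhindered 1,1-disubstituted alkene much faster than the hindered tetrasubstituted ring alkene, and NaIO4 cleaves diol 13 to the C9′ methyl ketone; the lutidine buffer protects the ketal.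

Step 6
Reactants: 14 1β-acetyl-7,7-ethylenedioxy-4,10β-dimethyl-Δ4(5)-octalin
Product: 16 1-(7,7-ethylenedioxy-4,10β-dimethyl-Δ4(5)-octalin-1β-yl)ethenyl trifluoromethanesulfonate, via potassium enolate 15 (not isolated)
Conditions: KN(SiMe3)2, THF, −78 °C; PhNTf2, −78 → 0 °C; aq. NH4Cl
Reagents that add atoms: N-phenylbis(trifluoromethanesulfonimide), O=S(=O)(N(c1ccccc1)S(=O)(=O)C(F)(F)F)C(F)(F)F
Why: Kinetic enolisation at the methyl group (the hindered tertiary C1–H is left alone, so C1 is not epimerised) and O-sulfonylation give the alkenyl triflate. Doing this before step 7 leaves only an electron-poor alkene beside C4=C5.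

Step 7
Reactants: 16 1-(7,7-ethylenedioxy-4,10β-dimethyl-Δ4(5)-octalin-1β-yl)ethenyl trifluoromethanesulfonate
Product: 17 1-(5α-bromo-7,7-ethylenedioxy-4β-hydroxy-4α,10β-dimethyl-trans-decalin-1β-yl)ethenyl trifluoromethanesulfonate
Conditions: NBS, THF–H2O (4:1), 0 °C, dark
Reagents that add atoms: N-bromosuccinimide, O=C1CCC(=O)N1Br; water, O
Why: Bromohydrin formation: the bromonium ion forms on the α face (anti to the C10 methyl) and water opens it axially at C4 from the β face (trans-diaxial, Fürst–Plattner opening, as in 5α-bromo-6β-hydroxy steroids). This sets C4 with axial OH and equatorial methyl; the alkenyl triflate is too electron-poor to compete.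

Step 8
Reactants: 17 1-(5α-bromo-7,7-ethylenedioxy-4β-hydroxy-4α,10β-dimethyl-trans-decalin-1β-yl)ethenyl trifluoromethanesulfonate
Product: 18 1-(7,7-ethylenedioxy-4β-hydroxy-4α,10β-dimethyl-5αH-trans-decalin-1β-yl)ethenyl trifluoromethanesulfonate
Conditions: Bu3SnH, AIBN (cat.), benzene, 80 °C
Reagents that add atoms: none
Why: Radical chain dehalogenation: the tertiary C5 radical should take hydrogen from Bu3SnH on the α face, anti to the C10 methyl and the axial C4 hydroxyl, giving the trans-decalin (the axial quench usual for ring-fusion decalyl radicals). The alkenyl triflate and the ketal are inert.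

Step 9
Reactants: 18 1-(7,7-ethylenedioxy-4β-hydroxy-4α,10β-dimethyl-5αH-trans-decalin-1β-yl)ethenyl trifluoromethanesulfonate; 19 1,3,5-trimethoxybenzene
Product: 22 7,7-ethylenedioxy-4α,10β-dimethyl-1β-[1-(2,4,6-trimethoxyphenyl)ethenyl]-5αH-trans-decalin-4β-ol, via 2,4,6-trimethoxyphenyllithium 20 (not isolated), via (2,4,6-trimethoxyphenyl)zinc chloride 21 (not isolated)
Conditions: 19 (3 equiv), n-BuLi, THF, 0 → 23 °C; ZnCl2; then 18, Pd2(dba)3 (2.5 mol %), SPhos (10 mol %), THF, 60 °C
Reagents that add atoms: 1,3,5-trimethoxybenzene (19), COc1cc(OC)cc(OC)c1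
Why: Negishi cross-coupling of the alkenyl triflate with arylzinc 21 (ortho-lithiation of 19 between two methoxy groups, then transmetalation); the dialkylbiarylphosphine ligand is suited to the di-ortho-substituted aryl partner. No benzylic cation is involved, so C1 cannot epimerise.

Step 10
Reactants: 22 7,7-ethylenedioxy-4α,10β-dimethyl-1β-[1-(2,4,6-trimethoxyphenyl)ethenyl]-5αH-trans-decalin-4β-ol; 23 2-bromopropene
Product: 26 4β-hydroxy-4α,10β-dimethyl-1β-[(1S)-3-methyl-1-(2,4,6-trimethoxyphenyl)but-3-en-1-yl]-5αH-trans-decalin-7-one, via B-alkyl-9-borabicyclononane adduct 24 (not isolated), via methallyl ketal 25 (not isolated)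
Conditions: 9-BBN-H (9-borabicyclo[3.3.1]nonane, 2.5 equiv), THF, 60 °C; then 23, PdCl2(dppf) (5 mol %), K3PO4 (aq), DMF, 50 °C; then 2 M HCl, THF, 23 °C
Reagents that add atoms: 2-bromopropene (23), CC(Br)=C; water, O
Why: Anti-Markovnikov hydroboration puts boron on the terminal CH2 and hydrogen on C9′ from the alkene face turned toward C2, in the conformer where the C9′–aryl bond eclipses C1–H and the aryl group avoids the C10 methyl (allylic strain); the other face is screened by C10 and C9, which should set (S)-C9′. B-alkyl Suzuki–Miyaura coupling then completes the isobutyl skeleton, and the acidic work-up hydrolyses the dioxolane.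

Step 11
Reactants: 26 4β-hydroxy-4α,10β-dimethyl-1β-[(1S)-3-methyl-1-(2,4,6-trimethoxyphenyl)but-3-en-1-yl]-5αH-trans-decalin-7-one
Product: 28 4β-hydroxy-4α,10β-dimethyl-1β-[(1S)-3-methyl-1-(2,4,6-trimethoxyphenyl)but-3-en-1-yl]-5αH-octal-7-en-7-yl trifluoromethanesulfonate, via dilithium alkoxide enolate 27 (not isolated)
Conditions: LiN(SiMe3)2 (2.3 equiv), THF, −78 °C; PhNTf2, −78 → 0 °C; aq. NH4Cl
Reagents that add atoms: N-phenylbis(trifluoromethanesulfonimide), O=S(=O)(N(c1ccccc1)S(=O)(=O)C(F)(F)F)C(F)(F)F
Why: Kinetic enolisation of the trans-fused C7 ketone toward C8 and O-sulfonylation (enol triflate formation); the hindered tertiary lithium alkoxide should not be sulfonylated at low temperature. A C6=C7 regioisomer would converge in step 13.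

Step 12
Reactants: 28 4β-hydroxy-4α,10β-dimethyl-1β-[(1S)-3-methyl-1-(2,4,6-trimethoxyphenyl)but-3-en-1-yl]-5αH-octal-7-en-7-yl trifluoromethanesulfonate
Product: 29 methyl 4β-hydroxy-4α,10β-dimethyl-1β-[(1S)-3-methyl-1-(2,4,6-trimethoxyphenyl)but-3-en-1-yl]-5αH-octal-7-ene-7-carboxylate
Conditions: Pd(OAc)2 (5 mol %), PPh3, CO (1 atm), MeOH, Et3N, DMF, 50 °C
Reagents that add atoms: carbon monoxide, [C-]#[O+]; methanol, CO
Why: Palladium-catalysed alkoxycarbonylation of an enol triflate: oxidative addition to zerovalent palladium, CO insertion and methanolysis give the conjugated ester and introduce C11.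

Step 13
Reactants: 29 methyl 4β-hydroxy-4α,10β-dimethyl-1β-[(1S)-3-methyl-1-(2,4,6-trimethoxyphenyl)but-3-en-1-yl]-5αH-octal-7-ene-7-carboxylate
Product: 30 methyl 4β-hydroxy-4α,10β-dimethyl-1β-[(1S)-3-methyl-1-(2,4,6-trimethoxyphenyl)butyl]-trans-decalin-7β-carboxylate
Conditions: H2 (1–3 atm), 10 % Pd on carbon, EtOAc, 23 °C
Reagents that add atoms: none
Why: Heterogeneous hydrogenation of both alkenes; hydrogen should add to C7=C8 from the α face, opposite the axial C10 methyl, giving the equatorial β ester. This is also the thermodynamic epimer, so NaOMe in MeOH would correct any axial isomer; the step sets C7.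

Step 14
Reactants: 30 methyl 4β-hydroxy-4α,10β-dimethyl-1β-[(1S)-3-methyl-1-(2,4,6-trimethoxyphenyl)butyl]-trans-decalin-7β-carboxylate
Product: 32 7β-(2-hydroxypropan-2-yl)-4α,10β-dimethyl-1β-[(1S)-3-methyl-1-(2,4,6-trimethoxyphenyl)butyl]-trans-decalin-4β-ol, via C7 methyl ketone 31 (not isolated)
Conditions: MeMgBr (6 equiv), THF, 0 → 23 °C; aq. NH4Cl
Reagents that add atoms: methylmagnesium bromide, C[Mg]Br
Why: Double Grignard addition to the ester through methyl ketone 31 gives the C11 dimethyl carbinol; the C4 alcohol is carried as its magnesium alkoxide.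

Step 15
Reactants: 32 7β-(2-hydroxypropan-2-yl)-4α,10β-dimethyl-1β-[(1S)-3-methyl-1-(2,4,6-trimethoxyphenyl)butyl]-trans-decalin-4β-ol
Product: 33 1β-[(1S)-1-(3,5-dibromo-2,4,6-trimethoxyphenyl)-3-methylbutyl]-7β-(2-hydroxypropan-2-yl)-4α,10β-dimethyl-trans-decalin-4β-ol
Conditions: NBS (2.1 equiv), MeCN, 0 → 23 °C, dark
Reagents that add atoms: N-bromosuccinimide, O=C1CCC(=O)N1Br
Why: Electrophilic aromatic bromination of the two free ring positions, each activated by two ortho and one para methoxy group; no alkene remains and the tertiary alcohols are inert to NBS.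

Step 16
Reactants: 33 1β-[(1S)-1-(3,5-dibromo-2,4,6-trimethoxyphenyl)-3-methylbutyl]-7β-(2-hydroxypropan-2-yl)-4α,10β-dimethyl-trans-decalin-4β-ol
Product: 36 5-[(1S)-1-[4β-hydroxy-7β-(2-hydroxypropan-2-yl)-4α,10β-dimethyl-trans-decalin-1β-yl]-3-methylbutyl]-2,4,6-trimethoxybenzene-1,3-dicarbaldehyde, via tetralithiated diol 34 (not isolated), via bis(hemiaminal alkoxide) 35 (not isolated)
Conditions: t-BuLi (6.5 equiv), THF, −78 → −40 °C; DMF, −78 → 0 °C; 1 M HCl
Reagents that add atoms: N,N-dimethylformamide, CN(C)C=O
Why: Deprotonation of both alcohols, twofold bromine–lithium exchange (each aryl C–Li flanked and chelated by two methoxy groups) and formylation with DMF; the hemiaminal alkoxides collapse to the dialdehyde on acidic work-up.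

Step 17
Reactants: 36 5-[(1S)-1-[4β-hydroxy-7β-(2-hydroxypropan-2-yl)-4α,10β-dimethyl-trans-decalin-1β-yl]-3-methylbutyl]-2,4,6-trimethoxybenzene-1,3-dicarbaldehyde
Product: 37 5-[(1S)-1-[(1R,4R,4aS,6S,8aR)-4-hydroxy-6-(2-hydroxypropan-2-yl)-4,8a-dimethyldecahydronaphthalen-1-yl]-3-methylbutyl]-2,4,6-trihydroxybenzene-1,3-dicarbaldehyde
Conditions: NaSEt (excess), DMF, 120 °C; then 1 M HCl
Reagents that add atoms: none
Why: Nucleophilic (SN2) demethylation by thiolate: every methoxy group is ortho or para to both formyl groups, so each phenoxide is a good leaving group, and the basic medium cannot ionise the tertiary alcohols. Acidification should release the hydrogen-bonded trihydroxy dialdehyde.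

## Compound list

In the names, locants and α/β follow the decalin numbering set out under "Structural features" (β = face of the C10 methyl).

1 | (S)-(+)-carvone, (5S)-2-methyl-5-(prop-1-en-2-yl)cyclohex-2-en-1-one | CC1=CC[C@@H](CC1=O)C(C)=C | starting material
2 | iodomethane | CI | starting material
3 | lithium α′-enolate of carvone (C1–OLi, C1=C6) | CC1=CC[C@@H](C=C1O[Li])C(C)=C | intermediate (not isolated)
4 | (5S,6R)-2,6-dimethyl-5-(prop-1-en-2-yl)cyclohex-2-en-1-one | CC(=C)[C@H]1CC=C(C)C(=O)[C@@H]1C | intermediate
5 | but-3-en-2-one | CC(=O)C=C | starting material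
6 | lithium α′-enolate of 4 (tetrasubstituted, cross-conjugated) | CC(=C)[C@H]1CC=C(C)C(O[Li])=C1C | intermediate (not isolated)
7 | (5R,6R)-2,6-dimethyl-6-(3-oxobutyl)-5-(prop-1-en-2-yl)cyclohex-2-en-1-one | CC(=C)[C@H]1CC=C(C)C(=O)[C@]1(C)CCC(C)=O | intermediate (not isolated)
8 | (4aR,5R)-8a-hydroxy-4a,8-dimethyl-5-(prop-1-en-2-yl)-3,4,4a,5,6,8a-hexahydronaphthalen-2(1H)-one (either C8a epimer) | CC(=C)[C@H]1CC=C(C)C2(O)CC(=O)CC[C@]12C | intermediate (not isolated)
9 | (4aR,5R)-4a,8-dimethyl-5-(prop-1-en-2-yl)-4,4a,5,6-tetrahydronaphthalen-2(3H)-one | CC(=C)[C@H]1CC=C(C)C2=CC(=O)CC[C@]12C | intermediate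
10 | lithium dienolate from 1,6-reduction of 9 (C7–OLi, C6=C7, C4=C5) | CC(=C)[C@H]1CCC(C)=C2C=C(O[Li])CC[C@]12C | intermediate (not isolated)
11 | (4aR,5R)-4a,8-dimethyl-5-(prop-1-en-2-yl)-3,4,4a,5,6,7-hexahydronaphthalen-2(1H)-one | CC(=C)[C@H]1CCC(C)=C2CC(=O)CC[C@]12C | intermediate
12 | 7,7-ethylenedioxy-1β-isopropenyl-4,10β-dimethyl-Δ4(5)-octalin | CC(=C)[C@H]1CCC(C)=C2CC3(OCCO3)CC[C@]12C | intermediate
13 | vicinal diol of 12 at the former isopropenyl group (either carbinol epimer) | CC(O)(CO)[C@H]1CCC(C)=C2CC3(OCCO3)CC[C@]12C | intermediate (not isolated)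
14 | 1β-acetyl-7,7-ethylenedioxy-4,10β-dimethyl-Δ4(5)-octalin | CC(=O)[C@H]1CCC(C)=C2CC3(OCCO3)CC[C@]12C | intermediate
15 | potassium enolate of 14 (terminal) | C=C(O[K])[C@H]1CCC(C)=C2CC3(OCCO3)CC[C@]12C | intermediate (not isolated)
16 | 1-(7,7-ethylenedioxy-4,10β-dimethyl-Δ4(5)-octalin-1β-yl)ethenyl trifluoromethanesulfonate | C=C(OS(=O)(=O)C(F)(F)F)[C@H]1CCC(C)=C2CC3(OCCO3)CC[C@]12C | intermediate
17 | 1-(5α-bromo-7,7-ethylenedioxy-4β-hydroxy-4α,10β-dimethyl-trans-decalin-1β-yl)ethenyl trifluoromethanesulfonate | C=C(OS(=O)(=O)C(F)(F)F)[C@H]1CC[C@@](C)(O)[C@@]2(Br)CC3(OCCO3)CC[C@]12C | intermediate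
18 | 1-(7,7-ethylenedioxy-4β-hydroxy-4α,10β-dimethyl-5αH-trans-decalin-1β-yl)ethenyl trifluoromethanesulfonate | C=C(OS(=O)(=O)C(F)(F)F)[C@H]1CC[C@@](C)(O)[C@H]2CC3(OCCO3)CC[C@]12C | intermediate
19 | 1,3,5-trimethoxybenzene | COc1cc(OC)cc(OC)c1 | starting material
20 | 2,4,6-trimethoxyphenyllithium | [Li]c1c(OC)cc(OC)cc1OC | intermediate (not isolated)
21 | (2,4,6-trimethoxyphenyl)zinc chloride | Cl[Zn]c1c(OC)cc(OC)cc1OC | intermediate (not isolated)
22 | 7,7-ethylenedioxy-4α,10β-dimethyl-1β-[1-(2,4,6-trimethoxyphenyl)ethenyl]-5αH-trans-decalin-4β-ol | C=C(c1c(OC)cc(OC)cc1OC)[C@H]1CC[C@@](C)(O)[C@H]2CC3(OCCO3)CC[C@]12C | intermediate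
23 | 2-bromopropene | CC(Br)=C | starting material
24 | 9-[(2S)-2-(7,7-ethylenedioxy-4β-hydroxy-4α,10β-dimethyl-trans-decalin-1β-yl)-2-(2,4,6-trimethoxyphenyl)ethyl]-9-borabicyclo[3.3.1]nonane | C1CC2CCCC(C1)B2C[C@H](c6c(OC)cc(OC)cc6OC)[C@H]3CC[C@@](C)(O)[C@H]4CC5(OCCO5)CC[C@]34C | intermediate (not isolated)
25 | 7,7-ethylenedioxy-4α,10β-dimethyl-1β-[(1S)-3-methyl-1-(2,4,6-trimethoxyphenyl)but-3-en-1-yl]-trans-decalin-4β-ol | CC(=C)C[C@H](c1c(OC)cc(OC)cc1OC)[C@H]1CC[C@@](C)(O)[C@H]2CC3(OCCO3)CC[C@]12C | intermediate (not isolated)
26 | 4β-hydroxy-4α,10β-dimethyl-1β-[(1S)-3-methyl-1-(2,4,6-trimethoxyphenyl)but-3-en-1-yl]-5αH-trans-decalin-7-one | CC(=C)C[C@H](c1c(OC)cc(OC)cc1OC)[C@H]1CC[C@@](C)(O)[C@H]2CC(=O)CC[C@]12C | intermediate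
27 | dilithium C4-alkoxide C7-enolate of 26 (C7=C8) | CC(=C)C[C@H](c1c(OC)cc(OC)cc1OC)[C@H]1CC[C@@](C)(O[Li])[C@H]2CC(O[Li])=CC[C@]12C | intermediate (not isolated)
28 | 4β-hydroxy-4α,10β-dimethyl-1β-[(1S)-3-methyl-1-(2,4,6-trimethoxyphenyl)but-3-en-1-yl]-5αH-octal-7-en-7-yl trifluoromethanesulfonate | CC(=C)C[C@H](c1c(OC)cc(OC)cc1OC)[C@H]1CC[C@@](C)(O)[C@H]2CC(OS(=O)(=O)C(F)(F)F)=CC[C@]12C | intermediate
29 | methyl 4β-hydroxy-4α,10β-dimethyl-1β-[(1S)-3-methyl-1-(2,4,6-trimethoxyphenyl)but-3-en-1-yl]-5αH-octal-7-ene-7-carboxylate | CC(=C)C[C@H](c1c(OC)cc(OC)cc1OC)[C@H]1CC[C@@](C)(O)[C@H]2CC(C(=O)OC)=CC[C@]12C | intermediate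
30 | methyl 4β-hydroxy-4α,10β-dimethyl-1β-[(1S)-3-methyl-1-(2,4,6-trimethoxyphenyl)butyl]-trans-decalin-7β-carboxylate | CC(C)C[C@H](c1c(OC)cc(OC)cc1OC)[C@H]1CC[C@@](C)(O)[C@H]2C[C@@H](C(=O)OC)CC[C@]12C | intermediate
31 | 7β-acetyl-4α,10β-dimethyl-1β-[(1S)-3-methyl-1-(2,4,6-trimethoxyphenyl)butyl]-trans-decalin-4β-ol | CC(C)C[C@H](c1c(OC)cc(OC)cc1OC)[C@H]1CC[C@@](C)(O)[C@H]2C[C@@H](C(C)=O)CC[C@]12C | intermediate (not isolated)
32 | 7β-(2-hydroxypropan-2-yl)-4α,10β-dimethyl-1β-[(1S)-3-methyl-1-(2,4,6-trimethoxyphenyl)butyl]-trans-decalin-4β-ol | CC(C)C[C@H](c1c(OC)cc(OC)cc1OC)[C@H]1CC[C@@](C)(O)[C@H]2C[C@@H](C(C)(C)O)CC[C@]12C | intermediate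
33 | 1β-[(1S)-1-(3,5-dibromo-2,4,6-trimethoxyphenyl)-3-methylbutyl]-7β-(2-hydroxypropan-2-yl)-4α,10β-dimethyl-trans-decalin-4β-ol | CC(C)C[C@H](c1c(OC)c(Br)c(OC)c(Br)c1OC)[C@H]1CC[C@@](C)(O)[C@H]2C[C@@H](C(C)(C)O)CC[C@]12C | intermediate
34 | 3′,5′-dilithio dilithium dialkoxide of 33 | CC(C)C[C@H](c1c(OC)c([Li])c(OC)c([Li])c1OC)[C@H]1CC[C@@](C)(O[Li])[C@H]2C[C@@H](C(C)(C)O[Li])CC[C@]12C | intermediate (not isolated)
35 | bis[lithium (dimethylamino)methanolate] adduct of 34 with DMF (either configuration at the two new carbons) | CC(C)C[C@H](c1c(OC)c(C(O[Li])N(C)C)c(OC)c(C(O[Li])N(C)C)c1OC)[C@H]1CC[C@@](C)(O[Li])[C@H]2C[C@@H](C(C)(C)O[Li])CC[C@]12C | intermediate (not isolated)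
36 | 5-[(1S)-1-[4β-hydroxy-7β-(2-hydroxypropan-2-yl)-4α,10β-dimethyl-trans-decalin-1β-yl]-3-methylbutyl]-2,4,6-trimethoxybenzene-1,3-dicarbaldehyde | CC(C)C[C@H](c1c(OC)c(C=O)c(OC)c(C=O)c1OC)[C@H]1CC[C@@](C)(O)[C@H]2C[C@@H](C(C)(C)O)CC[C@]12C | intermediate
37 | 5-[(1S)-1-[(1R,4R,4aS,6S,8aR)-4-hydroxy-6-(2-hydroxypropan-2-yl)-4,8a-dimethyldecahydronaphthalen-1-yl]-3-methylbutyl]-2,4,6-trihydroxybenzene-1,3-dicarbaldehyde | CC(C)C[C@H](c1c(O)c(C=O)c(O)c(C=O)c1O)[C@H]1CC[C@@](C)(O)[C@H]2C[C@@H](C(C)(C)O)CC[C@]12C | target

## Step count and least certain steps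

Total step count: 17. Longest linear sequence: 17 steps, from 1 to 37 (19 and 23 enter without steps of their own).

Step 2 (key step). What may go wrong: anionic polymerisation of the enone and proton transfer from the adduct to unreacted enolate, which would stall the Michael addition. The lithium enolate is hindered and the acceptor is unsubstituted, so both processes are plausible. Fallback: from 4, trap the kinetic enolate with Me3SiCl to give the trimethylsilyl dienol ether F1. Then carry out a Mukaiyama–Michael addition to 5 with BF3·OEt2 and i-PrOH in CH2Cl2 at −78 °C. This comes back to the route at diketone 7, which is isolated and cyclised to 9 with KOH in MeOH as in step 2.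

Step 10. What may go wrong: poor facial selectivity in the hydroboration, since control of C9′ rests on one preferred rotamer about C1–C9′, and slow addition to a hindered alkene. Fallback: from 22, a catalyst-controlled copper-catalysed protoboration (CuCl, chiral bisphosphine, NaOt-Bu, B2pin2, MeOH) gives the primary pinacol boronate F2 with C9′ set by the ligand. Zweifel olefination with isopropenyllithium (from 23 and t-BuLi), then I2 and NaOMe, comes back at 25, which is hydrolysed to 26 as in step 10.

Step 8. What may go wrong: loss of facial selectivity in hydrogen transfer to the nearly planar C5 radical, giving cis-fused material. Fallback: from 14, NBS in aqueous THF gives the bromohydrin F3. Dehydrobromination with 2,4,6-collidine at 120 °C gives the C5=C6 allylic alcohol F4. Hydrogenation over 10 % Pd on carbon adds hydrogen anti to the C10 methyl (the normal course for 5-ene steroids) and gives the saturated hydroxy ketone F5. KN(SiMe3)2 (2.2 equiv) and PhNTf2 then come back at 18.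

Step 16. What may go wrong: incomplete second bromine–lithium exchange or early protonation of an aryllithium, leading to mono-formylated or debrominated material. Fallback: from 32 (step 15 is then not needed), directed ortho-lithiation with n-BuLi and TMEDA between two methoxy groups and a DMF quench give the monoaldehyde F6. In-situ protection of its formyl group as the α-amino alkoxide with LiN(Me)CH2CH2NMe2, a second ortho-lithiation with n-BuLi and DMF then come back at 36.

Step 9. What may go wrong: slow transmetalation and reductive elimination between the di-ortho-substituted arylzinc and the α-branched alkenyl partner, or attack of the organometallic at sulfur of the triflate. Fallback: from 18, reverse the polarity by Miyaura borylation (B2pin2, PdCl2(dppf), KOAc, dioxane, 80 °C) to the alkenyl pinacol boronate F7. Suzuki–Miyaura coupling with commercial 2-bromo-1,3,5-trimethoxybenzene (Pd(OAc)2, SPhos, K3PO4, toluene–H2O) then comes back at 22.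

## Further compounds

F1 | step 2 | trimethylsilyl dienol ether of 4 (C1–OSiMe3, C1=C6) | CC(=C)[C@H]1CC=C(C)C(O[Si](C)(C)C)=C1C
F2 | step 10 | 2-[(2S)-2-(7,7-ethylenedioxy-4β-hydroxy-4α,10β-dimethyl-trans-decalin-1β-yl)-2-(2,4,6-trimethoxyphenyl)ethyl]-4,4,5,5-tetramethyl-1,3,2-dioxaborolane | CC1(C)OB(C[C@H](c2c(OC)cc(OC)cc2OC)[C@H]2CC[C@@](C)(O)[C@H]3CC4(OCCO4)CC[C@]23C)OC1(C)C
F3 | step 8 | 1β-acetyl-5α-bromo-7,7-ethylenedioxy-4α,10β-dimethyl-trans-decalin-4β-ol | CC(=O)[C@H]1CC[C@@](C)(O)[C@@]2(Br)CC3(OCCO3)CC[C@]12C
F4 | step 8 | 1β-acetyl-7,7-ethylenedioxy-4α,10β-dimethyl-Δ5(6)-octalin-4β-ol | CC(=O)[C@H]1CC[C@@](C)(O)C2=CC3(OCCO3)CC[C@]12C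
F5 | step 8 | 1β-acetyl-7,7-ethylenedioxy-4α,10β-dimethyl-5αH-trans-decalin-4β-ol | CC(=O)[C@H]1CC[C@@](C)(O)[C@H]2CC3(OCCO3)CC[C@]12C
F6 | step 16 | 3-[(1S)-1-[4β-hydroxy-7β-(2-hydroxypropan-2-yl)-4α,10β-dimethyl-trans-decalin-1β-yl]-3-methylbutyl]-2,4,6-trimethoxybenzaldehyde | CC(C)C[C@H](c1c(OC)cc(OC)c(C=O)c1OC)[C@H]1CC[C@@](C)(O)[C@H]2C[C@@H](C(C)(C)O)CC[C@]12C
F7 | step 9 | 7,7-ethylenedioxy-4α,10β-dimethyl-1β-[1-(4,4,5,5-tetramethyl-1,3,2-dioxaborolan-2-yl)ethenyl]-5αH-trans-decalin-4β-ol | C=C(B1OC(C)(C)C(C)(C)O1)[C@H]1CC[C@@](C)(O)[C@H]2CC3(OCCO3)CC[C@]12C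
A1 | alternative 1 | dimethyl 5-alkyl-2,6-dimethoxy-4-(triisopropylsilyloxy)benzene-1,3-dicarboxylate carrying the bis(trimethylsilyl)-protected terpene unit | CC(C)C[C@H](c1c(O[Si](C(C)C)(C(C)C)C(C)C)c(C(=O)OC)c(OC)c(C(=O)OC)c1OC)[C@H]1CC[C@@](C)(O[Si](C)(C)C)[C@H]2C[C@@H](C(C)(C)O[Si](C)(C)C)CC[C@]12C
A2 | alternative 1 | dimethyl 4,6-dimethoxy-2-oxo-2H-pyran-3,5-dicarboxylate | COC(=O)C1=C(OC)C(C(=O)OC)=C(OC)OC1=O
A3 | alternative 1 | triisopropylsilyl ynol ether with the bis(trimethylsilyl)-protected terpene unit on the propargylic carbon C9′ | CC(C)C[C@H](C#CO[Si](C(C)C)(C(C)C)C(C)C)[C@H]1CC[C@@](C)(O[Si](C)(C)C)[C@H]2C[C@@H](C(C)(C)O[Si](C)(C)C)CC[C@]12C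
A4 | alternative 2 | methyl trans-4-(tert-butyldimethylsilyloxy)-4,8a-dimethyl-6-oxodecahydronaphthalene-1-carboxylate (C1 ester axial) | COC(=O)[C@@H]1CC[C@@](C)(O[Si](C)(C)C(C)(C)C)[C@H]2CC(=O)CC[C@]12C
A5 | alternative 2 | methyl 2-[3-(tert-butyldimethylsilyloxy)but-3-en-1-yl]-3-methyl-6-oxoocta-3,7-dienoate | COC(=O)C(CCC(=C)O[Si](C)(C)C(C)(C)C)C(C)=CCC(=O)C=C
A6 | alternative 3 | trans-4a-methyl-4-[3-methyl-1-(2,4,6-trimethoxyphenyl)butyl]-3,4,4a,8a-tetrahydronaphthalene-1,7(2H,8H)-dione | CC(C)C[C@H](c1c(OC)cc(OC)cc1OC)[C@H]1CCC(=O)[C@H]2CC(=O)C=C[C@]12C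
A7 | alternative 3 | 7-methyl-4-(1-methyl-4-oxocyclohexa-2,5-dien-1-yl)-5-(2,4,6-trimethoxyphenyl)octanal with C4 and C5 as C1 and C9′ of 37 | CC(C)C[C@H](c1c(OC)cc(OC)cc1OC)[C@@H](CCC=O)C1(C)C=CC(=O)C=C1
A8 | alternative 3 | cis-fused C5 epimer of A6 | CC(C)C[C@H](c1c(OC)cc(OC)cc1OC)[C@H]1CCC(=O)[C@@H]2CC(=O)C=C[C@]12C
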